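The constants were set for the occasion; the result is computed.

Late in a run of this kind, target is being made and destroyed at once. Reagent that has crossed into the reaction phase turns substrate into target and attacks target by two routes, while protic impurity quenches reagent.

substrate 0.37 M; reagent in the second phase 0.555 M; protic impurity 0.185 M; time 2.5 min; volume of the second phase over the first 1.0

- target at 2.5 min, in percent of the substrate charged
- the change that raises the amount of target at 2.5 min, in percent of the substrate charged most ("none" if none brings more than 2 percentage points) (eta / alpha / none)
- amount of target at 2.5 min, in percent of the substrate charged, after eta

- in the second phase: reagent in the second phase; everything else is in the first
- charges count per volume of the first phase; a concentration in a rate is the amount of a species over the volume of its own phase; every rate counts per litre of the first phase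
- run time (flask): 2.5 min

    reagent in the reaction phase + target → over-reacted product (k1 = 0.0033 /M/s)
    reagent in the reaction phase + protic impurity → quenched reagent (k2 = 0.0082 /M/s)
    reagent in the reaction phase ⇌ reagent in the second phase, rate k3*([reagent in the reaction phase] - [reagent in the second phase]/K3) per volume of the first phase (K3 = 0.55, k3 = 0.016 /s)
    substrate + reagent in the reaction phase → target (k4 = 0.0048 /M/s)
    reagent in the reaction phase + target → over-reaction product (k5 = 0.0061 /M/s)

Two colleagues dispute where the end of this flask's run stands on that course. The first starts from the late end. Target's two loss routes together beat its making by a selectivity factor of 1.96, faster at equal concentrations, and that caps target at 25.3% of the substrate charged. She expects extra reagent to destroy what it makes, so she names none.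

The second starts from the early end, and I reckon her case by hand. Crossing relaxes in 0.370 min and leaves 64.5% of the reagent in the reaction phase. Reagent is consumed with a lifetime of 7.84 min, taken at the charged concentrations, so crossing is far quicker than consumption. The clock for this flask is then the exposure, the rate constant of target's making times the reaction-phase reagent integrated over time, which counts substrate lifetimes. Over the run it comes to 0.183, less than the 0.701 at which the cap falls.

Joining the ends, target is exp(−exposure) minus exp(−factor × exposure), divided by the factor less one, which gives 14.0%. Doubling the reagent charge doubles the exposure in this reckoning, whose lifetime does not contain that charge, and gives 21.4%. A doubled transfer coefficient trims the lag to 0.185 min, which takes exposure to 0.202. My choice is eta.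

Her number is the forecast: 14.2%, eta, then 21.7%, on the ground that “the target follows a consecutive-reaction profile driven by the time-integrated reagent concentration”.

The flask gives 14.3%, and 21.8% after eta, which gains 7.5 percentage points against 0.88 points for the faster transfer.

At 2.50 min in this flask target is still made 2.96 times as fast as it is used up. Put to use once more, the exposure gives the substrate left as 83.3% of the charge, and 83% stood.

For the same flask read at 10 min, the exposure comes to 0.545, still below the cap's 0.701, and the joined curve gives 24.6%. The simulation gives 25.0% there and 24.5% at 25.0 min, and that late region, with target near her 25.3%, is where the first colleague's ceiling is right.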